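**Plan**
Retrosynthesis: both C11=C12 bonds of the C40 chain are cut first (two Wittig reactions, C15 + C10 + C15), then each ring–alkyne bond C6–C7 (Sonogashira coupling of a cyclohexenyl triflate with (E)-3-methylpent-2-en-4-yn-1-ol), and last the C2–C3 bond of the hydroxylated ring B.
Enabling feature: in ring B (C1 CMe2, C2 CH2, C3 CHOH, C4 CH2, C5 C–Me, C6 C–alkyne) the alkyne carbon C6 can be a ketone, it sits next to the quaternary C1, and O–C3 is 1,4 to it. Opening this 4-hydroxy-2,2,6-trimethylcyclohexanone between C2 and C3 gives an aldehyde (C3) tethered to an isopropenyl silyloxy carbinol (C2=C1–C6).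
Forward, ring B: asymmetric crotylboration of 3-methylbut-3-en-2-one builds C5/C6; a Lewis acid then closes C2–C3 by a Prins cyclization ended by a 1,2-methyl shift from C6 to C1, which makes the gem-dimethyl carbon and the C6 ketone in the same event.
Stereochemistry: C3 (R), the only stereocenter of the target, is relayed in the chair of the ring closure from two helper centers, C6 (lost in the methyl shift) and C5 (lost on enol triflate formation).
Forward, chain: ring A is the dienyl triflate of 2,6,6-trimethylcyclohex-2-en-1-one; the ring A C15 phosphonium salt and the C10 dialdehyde give a C25 aldehyde, which the ring B C15 salt extends to C40. E geometry comes from the E building blocks and thermal equilibration of the two new double bonds.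

Key step: step 6

Assumption: the (R)-antipode of the 3,3'-dibromobinaphthol catalyst in step 2 is taken to give the (3R,4R) adduct; if the sense of induction is the reverse, the (S)-antipode is used and nothing else changes.
Assumption: compounds 1, 4, 14, 18 and 22 are taken as commercial.

**Step 1**
Reactants: 1 (E)-but-2-ene
Product: 3 diisopropyl (E)-but-2-en-1-ylboronate, via crotylpotassium 2 (not isolated)
Conditions: KOtBu, n-BuLi, THF, −78 to −50 °C; B(OiPr)3, −78 °C; HCl in Et2O (2 equiv), −78 °C to rt; filtration, distillation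
Reagents that add atoms: triisopropyl borate, CC(C)OB(OC(C)C)OC(C)C; potassium tert-butoxide, CC(C)(C)[O-].[K+] (its potassium stays only in 2)
Why: allylic metalation with the n-BuLi/KOtBu superbase gives the (E)-crotylpotassium, which keeps its geometry below −50 °C and is trapped on boron (metalation–borylation), acid then releasing the neutral boronate from the ate complex.

**Step 2**
Reactants: 3 diisopropyl (E)-but-2-en-1-ylboronate; 4 3-methylbut-3-en-2-one
Product: 5 (3R,4R)-2,3,4-trimethylhexa-1,5-dien-3-ol
Conditions: (R)-3,3'-dibromo-1,1'-bi-2-naphthol (15 mol %), PhCF3–toluene, −35 °C; aq. NaHCO3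
Reagents that add atoms: none
Why: chiral-diol-catalysed asymmetric crotylboration of a ketone, in which exchange of one isopropoxide for the binaphthol gives a more Lewis-acidic chiral boronate that adds through a closed chair transition state with the isopropenyl group equatorial, so the (E)-crotyl geometry should become the anti hydroxyl/methyl relationship and the catalyst should set the absolute configuration of both new centers.

**Step 3**
Reactants: 5 (3R,4R)-2,3,4-trimethylhexa-1,5-dien-3-ol
Product: 6 triethyl{[(3R,4R)-2,3,4-trimethylhexa-1,5-dien-3-yl]oxy}silane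
Conditions: Et3SiOTf, 2,6-lutidine, CH2Cl2, −78 to 0 °C
Reagents that add atoms: triethylsilyl trifluoromethanesulfonate, CC[Si](CC)(CC)OS(=O)(=O)C(F)(F)F
Why: silyl ether formation on the hindered tertiary allylic alcohol with a silyl triflate, the silyloxy group being the electron-releasing group that later ends the cationic cyclization.

**Step 4**
Reactants: 6 triethyl{[(3R,4R)-2,3,4-trimethylhexa-1,5-dien-3-yl]oxy}silane
Product: 8 (3R,4R)-3,4,5-trimethyl-4-[(triethylsilyl)oxy]hex-5-en-1-ol, via catechol boronate 7 (not isolated)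
Conditions: catecholborane, RhCl(PPh3)3 (2 mol %), THF, 0 °C to rt; then NaOH, H2O2, 0 °C
Reagents that add atoms: hydrogen peroxide, OO; catecholborane, B1Oc2ccccc2O1 (its boron and catechol stay only in 7)
Why: rhodium-catalysed anti-Markovnikov hydroboration discriminates sharply by alkene substitution, so the monosubstituted vinyl group should react and the 1,1-disubstituted isopropenyl group on the fully substituted carbon should not, and oxidation of the C–B bond with retention gives the primary alcohol (hydroboration–oxidation).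

**Step 5**
Reactants: 8 (3R,4R)-3,4,5-trimethyl-4-[(triethylsilyl)oxy]hex-5-en-1-ol
Product: 9 (3R,4R)-3,4,5-trimethyl-4-[(triethylsilyl)oxy]hex-5-enal
Conditions: TEMPO (10 mol %), PhI(OAc)2, CH2Cl2, rt
Reagents that add atoms: none
Why: oxoammonium (TEMPO) oxidation of a primary alcohol stops at the aldehyde and should leave the tertiary silyl ether and the alkene alone.

**Step 6**
Reactants: 9 (3R,4R)-3,4,5-trimethyl-4-[(triethylsilyl)oxy]hex-5-enal
Product: 10 (4R,6R)-4-hydroxy-2,2,6-trimethylcyclohexan-1-one
Conditions: Me2AlCl (1.5 equiv), CH2Cl2, −78 to −40 °C; then 1 M HCl, THF, 0 °C; chromatography to remove the C3-epimeric (cis) diastereomer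
Reagents that add atoms: none
Why: Proposed new method: the aldehyde–Me2AlCl complex is attacked at C3 by the terminal carbon C2 of the isopropenyl group through a chair (6-endo-trig at the alkene, carbonyl oxygen exocyclic), the positive charge building on C1 is quenched at once by a 1,2-shift of the methyl on C6, and the resulting silyloxocarbenium ion gives up Et3Si+ to chloride to unveil the C6 ketone. The closest known reaction types are the acetal-initiated Prins–pinacol cyclization of alkenyl silyloxy carbinols and the Me2AlCl-promoted type 2 carbonyl-ene cyclization of 5-methylhex-5-enals; an aldehyde-initiated closure ended by a ring-retaining methyl shift is the new element. The new stereocenter C3 is fixed in that chair by the two helper centers: C6 must place its methyl axial (parallel to the empty orbital on C1 and anti to the incoming C3) and its silyloxy group equatorial, and the C5 methyl, trans to the C6 methyl, is then axial on the other face, so the aluminium-bound oxygen on C3 can only be equatorial (axial would be syn-diaxial to the C5 methyl), which is O trans to the C5 methyl, that is (4R,6R). The step needs the shift to win over proton loss and the methyl to win over the ring carbon: a cation β to a silyloxy group is poorly stabilized unless the shift accompanies its formation, the shift ends in an oxocarbenium ion, and of the bonds on C6 only the exocyclic axial C–CH3 is parallel to the empty orbital, the C6–C5 ring bond lying near its nodal plane on the face already taken by C3. Because the C5 center is still in place, any C3 epimer is a diastereomer and is removed here, before C5 is flattened.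

**Step 7**
Reactants: 10 (4R,6R)-4-hydroxy-2,2,6-trimethylcyclohexan-1-one
Product: 11 (4R,6R)-2,2,6-trimethyl-4-[(triethylsilyl)oxy]cyclohexan-1-one
Conditions: Et3SiCl, imidazole, DMF, 0 °C to rt
Reagents that add atoms: chlorotriethylsilane, CC[Si](Cl)(CC)CC
Why: standard silyl ether formation on the secondary alcohol, a triethylsilyl ether being chosen because it should survive strong base and the coupling but fall off in acidic methanol in step 10.

**Step 8**
Reactants: 11 (4R,6R)-2,2,6-trimethyl-4-[(triethylsilyl)oxy]cyclohexan-1-one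
Product: 13 (4R)-2,6,6-trimethyl-4-[(triethylsilyl)oxy]cyclohex-1-en-1-yl trifluoromethanesulfonate, via potassium enolate 12 (not isolated)
Conditions: KN(SiMe3)2, THF, −78 to 0 °C; PhNTf2, −78 °C to rt
Reagents that add atoms: N-phenylbis(trifluoromethanesulfonimide), O=S(=O)(N(c1ccccc1)S(=O)(=O)C(F)(F)F)C(F)(F)F; potassium bis(trimethylsilyl)amide, C[Si](C)(C)[N-][Si](C)(C)C.[K+] (its potassium stays only in 12)
Why: the ketone has a single enolizable position (C5–H), so deprotonation and O-sulfonylation (enol triflate formation) can only give the tetrasubstituted C5=C6 enol triflate, which flattens the helper center C5, while the silyloxy group, γ to the carbonyl, cannot be eliminated.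

**Step 9**
Reactants: 13 (4R)-2,6,6-trimethyl-4-[(triethylsilyl)oxy]cyclohex-1-en-1-yl trifluoromethanesulfonate; 14 (E)-3-methylpent-2-en-4-yn-1-ol
Product: 15 (2E)-3-methyl-5-[(4R)-2,6,6-trimethyl-4-[(triethylsilyl)oxy]cyclohex-1-en-1-yl]pent-2-en-4-yn-1-ol
Conditions: Pd(PPh3)4 (5 mol %), CuI (10 mol %), Et3N, DMF, 50 °C, degassed
Reagents that add atoms: none
Why: Sonogashira coupling of an alkenyl triflate with a terminal alkyne (oxidative addition to zerovalent palladium, copper acetylide transmetalation) should form the C6–C7 bond without touching the E enynol geometry or the free primary alcohol.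

**Step 10**
Reactants: 15 (2E)-3-methyl-5-[(4R)-2,6,6-trimethyl-4-[(triethylsilyl)oxy]cyclohex-1-en-1-yl]pent-2-en-4-yn-1-ol
Product: 17 [(2E)-5-[(4R)-4-hydroxy-2,6,6-trimethylcyclohex-1-en-1-yl]-3-methylpent-2-en-4-yn-1-yl]triphenylphosphonium bromide, via diol 16 (not isolated)
Conditions: PPh3·HBr (1.2 equiv), MeOH, 0 °C to rt
Reagents that add atoms: triphenylphosphine hydrobromide, c1ccc(cc1)[PH+](c1ccccc1)c1ccccc1.[Br-]
Why: acidic methanol should remove the triethylsilyl ether, and the phosphine hydrobromide converts the primary allylic alcohol into the allylic phosphonium salt (phosphonium salt formation), while the secondary homoallylic alcohol at C3 is not ionized.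

**Step 11**
Reactants: 18 2,6,6-trimethylcyclohex-2-en-1-one
Product: 19 2,6,6-trimethylcyclohexa-1,3-dien-1-yl trifluoromethanesulfonate
Conditions: Tf2O, 2,6-di-tert-butyl-4-methylpyridine, CH2Cl2, 0 °C to rt
Reagents that add atoms: trifluoromethanesulfonic anhydride, O=S(=O)(OS(=O)(=O)C(F)(F)F)C(F)(F)F
Why: O-triflation of the enone followed by loss of the only available γ-proton (the other α-carbon is quaternary) should give the linear dienyl triflate (enol triflate formation), which already holds the 1,3-diene of ring A.

**Step 12**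
Reactants: 19 2,6,6-trimethylcyclohexa-1,3-dien-1-yl trifluoromethanesulfonate; 14 (E)-3-methylpent-2-en-4-yn-1-ol
Product: 20 (2E)-3-methyl-5-(2,6,6-trimethylcyclohexa-1,3-dien-1-yl)pent-2-en-4-yn-1-ol
Conditions: Pd(PPh3)4 (5 mol %), CuI (10 mol %), Et3N, DMF, 40 °C, degassed
Reagents that add atoms: none
Why: Sonogashira coupling of the dienyl triflate with the terminal alkyne, as in step 9, should join ring A to the E enynol.

**Step 13**
Reactants: 20 (2E)-3-methyl-5-(2,6,6-trimethylcyclohexa-1,3-dien-1-yl)pent-2-en-4-yn-1-ol
Product: 21 [(2E)-3-methyl-5-(2,6,6-trimethylcyclohexa-1,3-dien-1-yl)pent-2-en-4-yn-1-yl]triphenylphosphonium bromide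
Conditions: PPh3·HBr, MeOH–CH2Cl2, 0 °C to rt
Reagents that add atoms: triphenylphosphine hydrobromide, c1ccc(cc1)[PH+](c1ccccc1)c1ccccc1.[Br-]
Why: phosphonium salt formation from a primary allylic alcohol under mildly acidic conditions, which the gem-dimethyl-blocked cyclohexadiene (it cannot aromatize) should tolerate.

**Step 14**
Reactants: 21 [(2E)-3-methyl-5-(2,6,6-trimethylcyclohexa-1,3-dien-1-yl)pent-2-en-4-yn-1-yl]triphenylphosphonium bromide; 22 (2E,4E,6E)-2,7-dimethylocta-2,4,6-trienedial
Product: 25 (2E,4E,6E,8E,10E)-2,7,11-trimethyl-13-(2,6,6-trimethylcyclohexa-1,3-dien-1-yl)trideca-2,4,6,8,10-pentaen-12-ynal, via ylide 23 (not isolated), via 8Z aldehyde 24 (not isolated)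
Conditions: 22 (3 equiv), NaOMe, MeOH–CH2Cl2, 0 °C to rt, salt added slowly; then heptane, 80 °C, argon, dark
Reagents that add atoms: none
Why: Wittig olefination of one formyl group of the symmetrical dialdehyde, kept in excess so that mono-olefination should dominate, in which the semi-stabilized allylic ylide gives the new C=C as an E/Z mixture and warming should equilibrate the hindered Z isomer to the all-E aldehyde.

**Step 15**
Reactants: 17 [(2E)-5-[(4R)-4-hydroxy-2,6,6-trimethylcyclohex-1-en-1-yl]-3-methylpent-2-en-4-yn-1-yl]triphenylphosphonium bromide; 25 (2E,4E,6E,8E,10E)-2,7,11-trimethyl-13-(2,6,6-trimethylcyclohexa-1,3-dien-1-yl)trideca-2,4,6,8,10-pentaen-12-ynal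
Product: 28 (3R)-3',4',7,8,7',8'-hexadehydro-β,β-caroten-3-ol (all-E), via ylide 26 (not isolated), via 11Z isomer 27 (not isolated)
Conditions: NaOMe, MeOH–CH2Cl2, 0 °C to rt; then heptane–EtOAc, 80 °C, argon, dark; crystallization
Reagents that add atoms: none
Why: Wittig olefination with the free secondary alcohol left unprotected should complete the C40 chain, the new C11=C12 bond being brought to E by thermal equilibration of its hindered Z isomer, while C3 is remote from all reacting centers and keeps its configuration.

**Compound list**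
1 | (E)-but-2-ene | C/C=C/C | starting material
2 | (E)-but-2-en-1-ylpotassium | C/C=C/C[K] | intermediate (not isolated)
3 | diisopropyl (E)-but-2-en-1-ylboronate | C/C=C/CB(OC(C)C)OC(C)C | intermediate
4 | 3-methylbut-3-en-2-one | CC(=O)C(C)=C | starting material
5 | (3R,4R)-2,3,4-trimethylhexa-1,5-dien-3-ol | C=C(C)[C@](C)(O)[C@H](C)C=C | intermediate
6 | triethyl{[(3R,4R)-2,3,4-trimethylhexa-1,5-dien-3-yl]oxy}silane | C=C(C)[C@](C)(O[Si](CC)(CC)CC)[C@H](C)C=C | intermediate
7 | 2-[(3R,4R)-3,4,5-trimethyl-4-[(triethylsilyl)oxy]hex-5-en-1-yl]-1,3,2-benzodioxaborole | C=C(C)[C@](C)(O[Si](CC)(CC)CC)[C@H](C)CCB1Oc2ccccc2O1 | intermediate (not isolated)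
8 | (3R,4R)-3,4,5-trimethyl-4-[(triethylsilyl)oxy]hex-5-en-1-ol | C=C(C)[C@](C)(O[Si](CC)(CC)CC)[C@H](C)CCO | intermediate
9 | (3R,4R)-3,4,5-trimethyl-4-[(triethylsilyl)oxy]hex-5-enal | C=C(C)[C@](C)(O[Si](CC)(CC)CC)[C@H](C)CC=O | intermediate
10 | (4R,6R)-4-hydroxy-2,2,6-trimethylcyclohexan-1-one | C[C@@H]1C[C@@H](O)CC(C)(C)C1=O | intermediate
11 | (4R,6R)-2,2,6-trimethyl-4-[(triethylsilyl)oxy]cyclohexan-1-one | C[C@@H]1C[C@@H](O[Si](CC)(CC)CC)CC(C)(C)C1=O | intermediate
12 | potassium (4R)-2,6,6-trimethyl-4-[(triethylsilyl)oxy]cyclohex-1-en-1-olate | CC1=C([O-])C(C)(C)C[C@H](O[Si](CC)(CC)CC)C1.[K+] | intermediate (not isolated)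
13 | (4R)-2,6,6-trimethyl-4-[(triethylsilyl)oxy]cyclohex-1-en-1-yl trifluoromethanesulfonate | CC1=C(OS(=O)(=O)C(F)(F)F)C(C)(C)C[C@H](O[Si](CC)(CC)CC)C1 | intermediate
14 | (E)-3-methylpent-2-en-4-yn-1-ol | C#C/C(C)=C/CO | starting material
15 | (2E)-3-methyl-5-[(4R)-2,6,6-trimethyl-4-[(triethylsilyl)oxy]cyclohex-1-en-1-yl]pent-2-en-4-yn-1-ol | CC1=C(C#C/C(C)=C/CO)C(C)(C)C[C@H](O[Si](CC)(CC)CC)C1 | intermediate
16 | (2E)-5-[(4R)-4-hydroxy-2,6,6-trimethylcyclohex-1-en-1-yl]-3-methylpent-2-en-4-yn-1-ol | CC1=C(C#C/C(C)=C/CO)C(C)(C)C[C@H](O)C1 | intermediate (not isolated)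
17 | [(2E)-5-[(4R)-4-hydroxy-2,6,6-trimethylcyclohex-1-en-1-yl]-3-methylpent-2-en-4-yn-1-yl]triphenylphosphonium bromide | CC1=C(C#C/C(C)=C/C[P+](c2ccccc2)(c2ccccc2)c2ccccc2)C(C)(C)C[C@H](O)C1.[Br-] | intermediate
18 | 2,6,6-trimethylcyclohex-2-en-1-one | CC1=CCCC(C)(C)C1=O | starting material
19 | 2,6,6-trimethylcyclohexa-1,3-dien-1-yl trifluoromethanesulfonate | CC1=C(OS(=O)(=O)C(F)(F)F)C(C)(C)CC=C1 | intermediate
20 | (2E)-3-methyl-5-(2,6,6-trimethylcyclohexa-1,3-dien-1-yl)pent-2-en-4-yn-1-ol | CC1=C(C#C/C(C)=C/CO)C(C)(C)CC=C1 | intermediate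
21 | [(2E)-3-methyl-5-(2,6,6-trimethylcyclohexa-1,3-dien-1-yl)pent-2-en-4-yn-1-yl]triphenylphosphonium bromide | CC1=C(C#C/C(C)=C/C[P+](c2ccccc2)(c2ccccc2)c2ccccc2)C(C)(C)CC=C1.[Br-] | intermediate
22 | (2E,4E,6E)-2,7-dimethylocta-2,4,6-trienedial | O=C/C(C)=C/C=C/C=C(\C)C=O | starting material
23 | [(2E)-3-methyl-5-(2,6,6-trimethylcyclohexa-1,3-dien-1-yl)pent-2-en-4-yn-1-ylidene]triphenylphosphorane | CC1=C(C#C/C(C)=C/C=P(c2ccccc2)(c2ccccc2)c2ccccc2)C(C)(C)CC=C1 | intermediate (not isolated)
24 | (2E,4E,6E,8Z,10E)-2,7,11-trimethyl-13-(2,6,6-trimethylcyclohexa-1,3-dien-1-yl)trideca-2,4,6,8,10-pentaen-12-ynal | CC1=C(C#C/C(C)=C/C=C\C(C)=C\C=C\C=C(/C)C=O)C(C)(C)CC=C1 | intermediate (not isolated)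
25 | (2E,4E,6E,8E,10E)-2,7,11-trimethyl-13-(2,6,6-trimethylcyclohexa-1,3-dien-1-yl)trideca-2,4,6,8,10-pentaen-12-ynal | CC1=C(C#C/C(C)=C/C=C/C(C)=C/C=C/C=C(\C)C=O)C(C)(C)CC=C1 | intermediate
26 | [(2E)-5-[(4R)-4-hydroxy-2,6,6-trimethylcyclohex-1-en-1-yl]-3-methylpent-2-en-4-yn-1-ylidene]triphenylphosphorane | CC1=C(C#C/C(C)=C/C=P(c2ccccc2)(c2ccccc2)c2ccccc2)C(C)(C)C[C@H](O)C1 | intermediate (not isolated)
27 | (3R,11Z)-3',4',7,8,7',8'-hexadehydro-β,β-caroten-3-ol | CC1=C(C#C/C(C)=C/C=C/C(C)=C/C=C/C=C(C)/C=C\C=C(/C)C#CC2=C(C)C[C@@H](O)CC2(C)C)C(C)(C)CC=C1 | intermediate (not isolated)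
28 | (3R)-3',4',7,8,7',8'-hexadehydro-β,β-caroten-3-ol, all-E (CNP0250213.1) | CC1=C(C#C/C(C)=C/C=C/C(C)=C/C=C/C=C(C)/C=C/C=C(\C)C#CC2=C(C)C[C@@H](O)CC2(C)C)C(C)(C)CC=C1 | target

**Step count and risks**
Total step count: 15 (the reagent preparation in step 1 included).
Longest linear sequence: 11 steps (steps 1 to 10, then step 15).

Steps most likely to fail:

1. Step 6 (Proposed new method). The cation may lose a proton from its methyl group before the shift (ene-type outcome). The ring carbon may migrate instead of the methyl (ring contraction). The closure may run through the other chair and erode the facial selectivity at C3. The silyl ether oxygen may add to the activated aldehyde (five-membered acetal, silyl transfer). The Lewis acid may ionize the tertiary allylic silyl ether. Fallback, known chemistry only, with the stereocenters set by enzymes: it sets out from 18. Allylic oxidation of the ring CH2 next to the alkene (CrO3, 3,5-dimethylpyrazole, CH2Cl2, −20 °C) should give 2,6,6-trimethylcyclohex-2-ene-1,4-dione F1. An ene-reductase of the old yellow enzyme family (NADPH recycled with glucose dehydrogenase and glucose, buffer, 30 °C) should reduce the C=C bond to (6R)-2,2,6-trimethylcyclohexane-1,4-dione F2. A ketoreductase of the levodione reductase type (NADH recycling) should then reduce the less hindered C4 carbonyl to the (4R) alcohol, which comes back to the route at 10.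

2. Step 2. Facial discrimination between methyl and isopropenyl on the ketone may be insufficient, or an uncatalysed background addition may compete, so that the enantiomeric purity is too low; the enone may also oligomerize. Fallback, resolution instead of catalyst control: the material is carried through steps 3 to 6 as it is, and the fallback sets out from 10 of insufficient enantiomeric purity. Esterification with (S)-2-methoxy-2-phenylacetic acid (DCC, DMAP, CH2Cl2) should give (1R,5R)-3,3,5-trimethyl-4-oxocyclohexyl (2S)-2-methoxy-2-phenylacetate F3. This is freed by crystallization or chromatography from the diastereomeric ester of the enantiomer, (1S,5S)-3,3,5-trimethyl-4-oxocyclohexyl (2S)-2-methoxy-2-phenylacetate F4. Methanolysis of F3 (K2CO3, MeOH, 0 °C) comes back at 10; epimerization next to the ketone during this step would be of no consequence, since that center is flattened in step 8.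

3. Step 4. The isopropenyl group may be hydroborated as well, or a rhodium hydride may move the terminal double bond inward before borylation. Fallback, metathesis instead of hydroboration: it sets out from 6. Cross-metathesis with vinylboronic acid pinacol ester (second-generation Grubbs catalyst, CH2Cl2, 40 °C) should engage only the monosubstituted alkene and give triethyl{[(3R,4R,5E)-2,3,4-trimethyl-6-(4,4,5,5-tetramethyl-1,3,2-dioxaborolan-2-yl)hexa-1,5-dien-3-yl]oxy}silane F5. Oxidation of its C–B bond (NaBO3·4H2O, THF–H2O, rt) gives the enol and hence the aldehyde, so the fallback comes back at 9 and bypasses 7 and 8.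

**Further compounds**
F1 | step 6 | 2,6,6-trimethylcyclohex-2-ene-1,4-dione | CC1=CC(=O)CC(C)(C)C1=O
F2 | step 6 | (6R)-2,2,6-trimethylcyclohexane-1,4-dione | C[C@@H]1CC(=O)CC(C)(C)C1=O
F3 | step 2 | (1R,5R)-3,3,5-trimethyl-4-oxocyclohexyl (2S)-2-methoxy-2-phenylacetate | C[C@@H]1C[C@@H](OC(=O)[C@@H](OC)c2ccccc2)CC(C)(C)C1=O
F4 | step 2 | (1S,5S)-3,3,5-trimethyl-4-oxocyclohexyl (2S)-2-methoxy-2-phenylacetate | C[C@H]1C[C@H](OC(=O)[C@@H](OC)c2ccccc2)CC(C)(C)C1=O
F5 | step 4 | triethyl{[(3R,4R,5E)-2,3,4-trimethyl-6-(4,4,5,5-tetramethyl-1,3,2-dioxaborolan-2-yl)hexa-1,5-dien-3-yl]oxy}silane | C=C(C)[C@](C)(O[Si](CC)(CC)CC)[C@H](C)/C=C/B1OC(C)(C)C(C)(C)O1
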